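**Retrosynthetic overview**
1. The target is the C6 3,4-dimethoxybenzoate of a trans-fused hydroazulenone diol; the last events are C4 desilylation and acylation of the secondary C6 hydroxyl.
2. The strategy rests on C6 being a secondary allylic carbinol inside the seven-membered ring (C1–C5–C6–C7=C8–C9–C10), bonded directly to the C7=C8 enone alkene. The ring bond C6–C7 and the C6 stereocentre are therefore made together from a C6 aldehyde on C5 and a C7 alkenylchromium (intramolecular Nozaki–Hiyama–Kishi closure of a Z-β-iodoenone).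
3. The Z-iodoenone arm on C1 comes from a C9 aldehyde (from a C1 vinyl group) by ethynyl addition, hydroxyl-directed anti-carbomagnesiation/iodination (methyl to C8, iodine to C7) and oxidation.
4. The cyclopentane triad is set in relay: C1 by enantioselective copper-catalysed conjugate addition of a 1-(trimethylsilyl)vinyl alane to 3-methylcyclopent-2-en-1-one, C5 by hydroxymethylation of the trapped enolate anti to the bulky silylvinyl group, C4 by isopropyl addition anti to the C5 substituent.
5. Ring order: the five-membered ring is present from the start; the seven-membered ring is closed once, late, in the key step.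

Key step: step 13

Assumption: the absolute sense of step 1 follows the ligand enantiomer; the enantiomer that gives the (S)-configured quaternary carbon is used.
Remark: atoms are numbered as in the target (C1 angular methyl carbon, C2, C3, C4 isopropyl carbinol, C5 ring-fusion CH, C6 acyloxy CH, C7=C8 with methyl on C8, C9 ketone, C10 CH2); α is the face of H5, β the face of the C1 methyl.

Step 1
Reactants: 1 3-methylcyclopent-2-en-1-one; 2 ethynyltrimethylsilane
Product: 5 trimethyl({(3S)-3-methyl-3-[1-(trimethylsilyl)ethenyl]cyclopent-1-en-1-yl}oxy)silane, via alkenylalane 3 (not isolated), via aluminium enolate 4 (not isolated)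
Conditions: 2, iBu2AlH, hexane/THF, 55 °C; then 1, Cu(OTf)2 (5 mol%), chiral sulfonate-bearing imidazolinium salt (carbene ligand precursor, 5 mol%), THF, −30 °C to rt; then Me3SiOTf, −78 °C
Reagents that add atoms: trimethylsilyl trifluoromethanesulfonate, C[Si](C)(C)OS(=O)(=O)C(F)(F)F
Why: Hydroalumination of the silylalkyne places aluminium on the silicon-bearing carbon, and the catalyst formed from Cu(OTf)2 and the chiral carbene ligand transfers this 1-silylvinyl group to one face of the β-methyl enone (enantioselective copper-catalysed conjugate addition of an alkenylaluminium to a β-substituted cyclic enone), which sets the quaternary C1 as (S), while silylation of the regiodefined aluminium enolate stores the C4–C5 enolate position as the silyl enol ether.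

Step 2
Reactants: 5 silyl enol ether; 6 formaldehyde (37% aqueous solution)
Product: 7 (2S,3S)-2-(hydroxymethyl)-3-methyl-3-[1-(trimethylsilyl)ethenyl]cyclopentan-1-one
Conditions: aq. HCHO, Yb(OTf)3 (10 mol%), THF, rt
Reagents that add atoms: none
Why: Mukaiyama aldol hydroxymethylation of the silyl enol ether catalysed by Yb(OTf)3 in water-containing THF, in which formaldehyde should attack C5 on the face away from the bulky 1-(trimethylsilyl)vinyl group on the neighbouring quaternary C1, so that C6 ends up trans to that group and cis to the C1 methyl.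

Step 3
Reactants: 7 hydroxymethyl ketone
Product: 8 (2S,3S)-3-methyl-2-[(naphthalen-2-ylmethoxy)methyl]-3-[1-(trimethylsilyl)ethenyl]cyclopentan-1-one
Conditions: 2-naphthylmethyl 2,2,2-trichloroacetimidate, TfOH (5 mol%), CH2Cl2/cyclohexane, 0 °C
Reagents that add atoms: 2-naphthylmethyl 2,2,2-trichloroacetimidate, N=C(OCc1ccc2ccccc2c1)C(Cl)(Cl)Cl
Why: Acid-catalysed imidate etherification protects the primary alcohol without base, so the β-hydroxy ketone should neither eliminate nor undergo retro-aldol cleavage, and the 2-naphthylmethyl ether tolerates the acid of step 4 and organometallic reagents yet is removable oxidatively beside a triethylsilyl ether; no stereocentre is touched.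

Step 4
Reactants: 8 silylvinyl ketone
Product: 9 (2S,3R)-3-ethenyl-3-methyl-2-[(naphthalen-2-ylmethoxy)methyl]cyclopentan-1-one
Conditions: CF3CO2H (5 equiv), CH2Cl2, 0 °C
Reagents that add atoms: none
Why: Protodesilylation of the vinylsilane (ipso protonation and loss of silicon from the β-silyl cation) unmasks the plain vinyl group for the later hydroboration and leaves the C5 substituent as the only strong steric bias for step 5, with short contact at 0 °C chosen so that C5 is not equilibrated through the enol.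

Step 5
Reactants: 9 vinyl ketone; 10 isopropylmagnesium chloride
Product: 11 (1R,2S,3R)-3-ethenyl-3-methyl-2-[(naphthalen-2-ylmethoxy)methyl]-1-(propan-2-yl)cyclopentan-1-ol
Conditions: iPrMgCl, LaCl3·2LiCl (30 mol%), THF, 0 °C
Reagents that add atoms: none
Why: Grignard 1,2-addition promoted by LaCl3·2LiCl should suppress enolisation and β-hydride reduction of the hindered ketone, and because the two C1 substituents (methyl and vinyl) are of similar size the face is chosen by the C5 side chain, attack anti to it giving isopropyl cis to H5 and the C4 hydroxyl cis to C6.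

Step 6
Reactants: 11 tertiary alcohol
Product: 12 triethyl({(1R,2S,3R)-3-ethenyl-3-methyl-2-[(naphthalen-2-ylmethoxy)methyl]-1-(propan-2-yl)cyclopentyl}oxy)silane
Conditions: Et3SiOTf, 2,6-lutidine, CH2Cl2, −78 to 0 °C
Reagents that add atoms: triethylsilyl trifluoromethanesulfonate, CC[Si](CC)(CC)OS(=O)(=O)C(F)(F)F
Why: Silyl triflate silylation of the hindered tertiary alcohol, giving an ether that blocks retro-aldol cleavage and dehydration once C6 is an aldehyde and that adds bulk on the β-face next to C6 for the ring closure.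

Step 7
Reactants: 12 vinyl silyl ether
Product: 14 2-{(1R,2S,3R)-1-methyl-2-[(naphthalen-2-ylmethoxy)methyl]-3-(propan-2-yl)-3-[(triethylsilyl)oxy]cyclopentyl}ethan-1-ol, via alkylborane 13 (not isolated)
Conditions: 9-BBN, THF, 0 to 50 °C; then NaOH, H2O2, 0 °C
Reagents that add atoms: hydrogen peroxide, OO
Why: Anti-Markovnikov hydroboration–oxidation of the only alkene puts the hydroxyl on the terminal carbon (C9) and creates no stereocentre.

Step 8
Reactants: 14 primary alcohol
Product: 15 {(1R,2S,3R)-1-methyl-2-[(naphthalen-2-ylmethoxy)methyl]-3-(propan-2-yl)-3-[(triethylsilyl)oxy]cyclopentyl}acetaldehyde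
Conditions: Dess–Martin periodinane, NaHCO3, CH2Cl2, 0 °C to rt
Reagents that add atoms: none
Why: Dess–Martin oxidation of the primary alcohol to the C9 aldehyde, whose α-carbon C10 is a CH2 next to a quaternary carbon, so nothing can epimerise.

Step 9
Reactants: 15 aldehyde; 16 ethynylmagnesium bromide
Product: 17 1-{(1R,2S,3R)-1-methyl-2-[(naphthalen-2-ylmethoxy)methyl]-3-(propan-2-yl)-3-[(triethylsilyl)oxy]cyclopentyl}but-3-yn-2-ol (both C9 epimers)
Conditions: HC≡CMgBr, THF, −78 to 0 °C
Reagents that add atoms: none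
Why: Grignard addition to the aldehyde gives the propargylic alcohol, and the uncontrolled C9 carbinol centre does not matter because C9 becomes a ketone in step 12.

Step 10
Reactants: 17 propargylic alcohol; 18 methylmagnesium bromide
Product: 20 (3Z)-4-iodo-3-methyl-1-{(1R,2S,3R)-1-methyl-2-[(naphthalen-2-ylmethoxy)methyl]-3-(propan-2-yl)-3-[(triethylsilyl)oxy]cyclopentyl}but-3-en-2-ol (both C9 epimers), via alkenylmagnesium alkoxide 19 (not isolated)
Conditions: MeMgBr (4 equiv), CuI (20 mol%), THF, −20 °C to rt; then I2, −40 to 0 °C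
Reagents that add atoms: iodine, [I][I]
Why: Hydroxyl-directed copper-catalysed anti-carbomagnesiation of the propargylic alkoxide delivers methyl to C8 and magnesium to C7 inside a five-membered magnesium chelate, so magnesium and then iodine (iodinolysis with retention) sit cis to C9, which is the Z geometry the ring alkene needs.

Step 11
Reactants: 20 Z-iodo allylic alcohol
Product: 21 (3Z)-1-{(1R,2S,3R)-2-(hydroxymethyl)-1-methyl-3-(propan-2-yl)-3-[(triethylsilyl)oxy]cyclopentyl}-4-iodo-3-methylbut-3-en-2-ol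
Conditions: DDQ, CH2Cl2/pH 7 buffer, 0 °C to rt
Reagents that add atoms: none
Why: Oxidative cleavage of the 2-naphthylmethyl ether (hydride abstraction, then hydrolysis of the oxocarbenium ion) frees the C6 hydroxyl while the tertiary silyl ether and the alkenyl iodide should survive, and any oxidation of the allylic C9 alcohol by DDQ only anticipates step 12.

Step 12
Reactants: 21 diol
Product: 22 (1R,2R,5R)-2-[(3Z)-4-iodo-3-methyl-2-oxobut-3-en-1-yl]-2-methyl-5-(propan-2-yl)-5-[(triethylsilyl)oxy]cyclopentane-1-carbaldehyde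
Conditions: Dess–Martin periodinane (3 equiv), NaHCO3, CH2Cl2, 0 °C to rt
Reagents that add atoms: none
Why: Double Dess–Martin oxidation turns the primary C6 alcohol into the aldehyde and the allylic C9 alcohol into the ketone under buffered non-basic conditions, which should leave the Z-iodoenone geometry and C5 intact (the formyl group is already anti to the isopropyl group and to the C10 arm).

Step 13
Reactants: 22 Z-iodoenone aldehyde
Product: 24 (1R,3aR,8S,8aS)-8-hydroxy-3a,6-dimethyl-1-(propan-2-yl)-1-[(triethylsilyl)oxy]-2,3,3a,4,8,8a-hexahydroazulen-5(1H)-one, via alkenylchromium 23 (not isolated)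
Conditions: CrCl2 (8 equiv), NiCl2 (2 mol%), degassed DMSO, rt, 0.005 M, slow addition of 22
Reagents that add atoms: none
Why: Divalent chromium reduces NiCl2 to zerovalent nickel, which inserts into the C7–I bond; transmetallation to trivalent chromium gives alkenylchromium 23 with retention of geometry, and 23 adds to the C6 aldehyde but not to the C9 ketone (intramolecular Nozaki–Hiyama–Kishi alkenyl halide–aldehyde coupling, an established way to close medium rings at an allylic carbinol and precedented for β-iodo-α,β-unsaturated carbonyl partners). The seven-membered ring C1–C5–C6–C7–C8–C9–C10 is closed by 7-exo-trig attack of C7 on the carbonyl carbon C6 with C7=C8 endocyclic, and the cis ring alkene this requires is fixed by the Z iodide. The new C6 stereocentre is controlled by the trans-disposed C5 and C1 substituents: in the chair-like transition state of the forming trans-fused ring the chromium-bound oxygen should take the outer pseudo-equatorial position gauche to H5, while the small H6 points into the pocket under the five-membered ring between C1 and C4, syn to the C1 methyl, which gives the 6α (S) alcohol. The step needs this face selectivity, aldehyde-over-ketone chemoselectivity and no epimerisation at C5; the first is secured by the C1 methyl and the bulky C4 triethylsilyl ether, which crowd the axial position for the metal alkoxide, the second by the known preference of alkenylchromium species for aldehydes, the third by the neutral conditions. High dilution keeps the coupling intramolecular.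

Step 14
Reactants: 24 silyl-protected hydroxy enone
Product: 25 (1R,3aR,8S,8aS)-1,8-dihydroxy-3a,6-dimethyl-1-(propan-2-yl)-2,3,3a,4,8,8a-hexahydroazulen-5(1H)-one
Conditions: HF·pyridine, pyridine, THF, 0 °C to rt
Reagents that add atoms: none
Why: Buffered fluoride cleavage of the tertiary triethylsilyl ether, mild enough that the γ-hydroxy enone should not isomerise and no stereocentre is touched.

Step 15
Reactants: 25 diol; 26 3,4-dimethoxybenzoyl chloride
Product: 27 (1R,3aR,8S,8aS)-1-hydroxy-3a,6-dimethyl-5-oxo-1-(propan-2-yl)-1,2,3,3a,4,5,8,8a-octahydroazulen-8-yl 3,4-dimethoxybenzoate (target)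
Conditions: 26, DMAP, Et3N, CH2Cl2, 0 °C to rt
Reagents that add atoms: none
Why: DMAP-catalysed acylation should occur only at the secondary allylic C6 hydroxyl because the C4 hydroxyl is tertiary and hindered, and it proceeds with retention at C6.

**Compound list**
1 | 3-methylcyclopent-2-en-1-one | CC1=CC(=O)CC1 | starting material
2 | ethynyltrimethylsilane | C#C[Si](C)(C)C | starting material
3 | diisobutyl[1-(trimethylsilyl)ethenyl]aluminium | C=C([Si](C)(C)C)[Al](CC(C)C)CC(C)C | intermediate (not isolated)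
4 | diisobutylaluminium enolate of (S)-3-methyl-3-[1-(trimethylsilyl)ethenyl]cyclopentanone | C=C([Si](C)(C)C)[C@@]1(C)CCC(O[Al](CC(C)C)CC(C)C)=C1 | intermediate (not isolated)
5 | trimethyl({(3S)-3-methyl-3-[1-(trimethylsilyl)ethenyl]cyclopent-1-en-1-yl}oxy)silane | C=C([Si](C)(C)C)[C@@]1(C)CCC(O[Si](C)(C)C)=C1 | intermediate
6 | formaldehyde | C=O | starting material
7 | (2S,3S)-2-(hydroxymethyl)-3-methyl-3-[1-(trimethylsilyl)ethenyl]cyclopentan-1-one | C=C([Si](C)(C)C)[C@@]1(C)CCC(=O)[C@@H]1CO | intermediate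
8 | (2S,3S)-3-methyl-2-[(naphthalen-2-ylmethoxy)methyl]-3-[1-(trimethylsilyl)ethenyl]cyclopentan-1-one | C=C([Si](C)(C)C)[C@@]1(C)CCC(=O)[C@@H]1COCc1ccc2ccccc2c1 | intermediate
9 | (2S,3R)-3-ethenyl-3-methyl-2-[(naphthalen-2-ylmethoxy)methyl]cyclopentan-1-one | C=C[C@@]1(C)CCC(=O)[C@@H]1COCc1ccc2ccccc2c1 | intermediate
10 | isopropylmagnesium chloride | CC(C)[Mg]Cl | starting material
11 | (1R,2S,3R)-3-ethenyl-3-methyl-2-[(naphthalen-2-ylmethoxy)methyl]-1-(propan-2-yl)cyclopentan-1-ol | C=C[C@@]1(C)CC[C@@](O)(C(C)C)[C@@H]1COCc1ccc2ccccc2c1 | intermediate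
12 | triethyl({(1R,2S,3R)-3-ethenyl-3-methyl-2-[(naphthalen-2-ylmethoxy)methyl]-1-(propan-2-yl)cyclopentyl}oxy)silane | C=C[C@@]1(C)CC[C@@](O[Si](CC)(CC)CC)(C(C)C)[C@@H]1COCc1ccc2ccccc2c1 | intermediate
13 | 9-(2-{(1S,2S,3R)-1-methyl-2-[(naphthalen-2-ylmethoxy)methyl]-3-(propan-2-yl)-3-[(triethylsilyl)oxy]cyclopentyl}ethyl)-9-borabicyclo[3.3.1]nonane | B1(CC[C@@]3(C)CC[C@@](O[Si](CC)(CC)CC)(C(C)C)[C@@H]3COCc4ccc5ccccc5c4)C2CCCC1CCC2 | intermediate (not isolated)
14 | 2-{(1R,2S,3R)-1-methyl-2-[(naphthalen-2-ylmethoxy)methyl]-3-(propan-2-yl)-3-[(triethylsilyl)oxy]cyclopentyl}ethan-1-ol | OCC[C@@]1(C)CC[C@@](O[Si](CC)(CC)CC)(C(C)C)[C@@H]1COCc1ccc2ccccc2c1 | intermediate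
15 | {(1R,2S,3R)-1-methyl-2-[(naphthalen-2-ylmethoxy)methyl]-3-(propan-2-yl)-3-[(triethylsilyl)oxy]cyclopentyl}acetaldehyde | O=CC[C@@]1(C)CC[C@@](O[Si](CC)(CC)CC)(C(C)C)[C@@H]1COCc1ccc2ccccc2c1 | intermediate
16 | ethynylmagnesium bromide | C#C[Mg]Br | starting material
17 | 1-{(1R,2S,3R)-1-methyl-2-[(naphthalen-2-ylmethoxy)methyl]-3-(propan-2-yl)-3-[(triethylsilyl)oxy]cyclopentyl}but-3-yn-2-ol (both C9 epimers) | C#CC(O)C[C@@]1(C)CC[C@@](O[Si](CC)(CC)CC)(C(C)C)[C@@H]1COCc1ccc2ccccc2c1 | intermediate
18 | methylmagnesium bromide | C[Mg]Br | starting material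
19 | bromomagnesium alkoxide of the (Z)-4-(bromomagnesio)-3-methylbut-3-en-2-ol formed from 17 (magnesium on C7 cis to C9) | Br[Mg]/C=C(/C)C(O[Mg]Br)C[C@@]1(C)CC[C@@](O[Si](CC)(CC)CC)(C(C)C)[C@@H]1COCc1ccc2ccccc2c1 | intermediate (not isolated)
20 | (3Z)-4-iodo-3-methyl-1-{(1R,2S,3R)-1-methyl-2-[(naphthalen-2-ylmethoxy)methyl]-3-(propan-2-yl)-3-[(triethylsilyl)oxy]cyclopentyl}but-3-en-2-ol (both C9 epimers) | I/C=C(/C)C(O)C[C@@]1(C)CC[C@@](O[Si](CC)(CC)CC)(C(C)C)[C@@H]1COCc1ccc2ccccc2c1 | intermediate
21 | (3Z)-1-{(1R,2S,3R)-2-(hydroxymethyl)-1-methyl-3-(propan-2-yl)-3-[(triethylsilyl)oxy]cyclopentyl}-4-iodo-3-methylbut-3-en-2-ol | I/C=C(/C)C(O)C[C@@]1(C)CC[C@@](O[Si](CC)(CC)CC)(C(C)C)[C@@H]1CO | intermediate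
22 | (1R,2R,5R)-2-[(3Z)-4-iodo-3-methyl-2-oxobut-3-en-1-yl]-2-methyl-5-(propan-2-yl)-5-[(triethylsilyl)oxy]cyclopentane-1-carbaldehyde | I/C=C(/C)C(=O)C[C@@]1(C)CC[C@@](O[Si](CC)(CC)CC)(C(C)C)[C@@H]1C=O | intermediate (key-step precursor)
23 | (Z)-alkenylchromium dichloride from 22 (trivalent chromium in place of iodine at C7) | Cl[Cr](Cl)/C=C(/C)C(=O)C[C@@]1(C)CC[C@@](O[Si](CC)(CC)CC)(C(C)C)[C@@H]1C=O | intermediate (not isolated)
24 | (1R,3aR,8S,8aS)-8-hydroxy-3a,6-dimethyl-1-(propan-2-yl)-1-[(triethylsilyl)oxy]-2,3,3a,4,8,8a-hexahydroazulen-5(1H)-one | O[C@H]1C=C(C)C(=O)C[C@@]2(C)CC[C@@](O[Si](CC)(CC)CC)(C(C)C)[C@H]12 | intermediate (key-step product)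
25 | (1R,3aR,8S,8aS)-1,8-dihydroxy-3a,6-dimethyl-1-(propan-2-yl)-2,3,3a,4,8,8a-hexahydroazulen-5(1H)-one | O[C@H]1C=C(C)C(=O)C[C@@]2(C)CC[C@@](O)(C(C)C)[C@H]12 | intermediate
26 | 3,4-dimethoxybenzoyl chloride | COc1ccc(C(=O)Cl)cc1OC | starting material
27 | (1R,3aR,8S,8aS)-1-hydroxy-3a,6-dimethyl-5-oxo-1-(propan-2-yl)-1,2,3,3a,4,5,8,8a-octahydroazulen-8-yl 3,4-dimethoxybenzoate | COc1ccc(C(=O)O[C@H]2C=C(C)C(=O)C[C@@]3(C)CC[C@@](O)(C(C)C)[C@H]23)cc1OC | target

Total step count: 15
Longest linear sequence: 15 steps (1 to 27)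

**Steps most likely to fail**

1. Step 13 (ring closure). The addition to the C6 aldehyde may show poor facial selectivity, the chromium-bound oxygen accepting the axial position under the ring, so that the 6β-alcohol becomes a main product. Fallback: the route sets out again from 22, the closure is run as before, and the (8R)-configured 6β-alcohol F1 is taken on. Mitsunobu esterification with 3,4-dimethoxybenzoic acid (PPh3, DIAD, toluene, 0 °C to rt) inverts C6 and installs the acyl group in one operation, giving the silyl-protected 6α-ester F2. HF·pyridine then removes the triethylsilyl group and the route is rejoined at 27.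

2. Step 10 (carbomagnesiation). Addition across the alkyne at the hindered secondary propargylic alkoxide may stall or lose regiocontrol, with metallation of the terminal alkyne C–H competing. Fallback: from aldehyde 15, EtMgBr gives the secondary alcohol F3 and Dess–Martin oxidation gives the ethyl ketone F4. Claisen formylation (NaH, HCO2Et, THF) at the less hindered C8 methylene gives the hydroxymethylene ketone F5, whose chelated sodium enolate (NaH, then PhNTf2) is sulfonylated on the formyl oxygen to give the Z-enol triflate F6. DDQ removes the naphthylmethyl group to give the primary alcohol F7, and Dess–Martin oxidation gives the aldehyde F8. The same CrCl2/NiCl2 closure, now of an alkenyl triflate, rejoins the route at 24.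

3. Step 4 (protodesilylation). The acid may enolise the ketone and erode the C5 configuration once silicon is gone, or attack the naphthylmethyl ether. Fallback: from 8 the silicon is kept. Addition of iPrMgCl with LaCl3·2LiCl gives the tertiary alcohol F9 (attack anti to the C5 side chain, the silylvinyl group lying pseudo-equatorial), and Et3SiOTf/2,6-lutidine gives the bis-silyl compound F10. BH3·THF followed by NaOH/H2O2 places the hydroxyl on the terminal carbon to give the 2-silyl alcohol F11. Dess–Martin oxidation gives the α-silyl aldehyde F12, whose C–Si bond is cleaved with K2CO3 in MeOH, and the route is rejoined at 15.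

**Further compounds**
F1 | step 13 | (1R,3aR,8R,8aS)-8-hydroxy-3a,6-dimethyl-1-(propan-2-yl)-1-[(triethylsilyl)oxy]-2,3,3a,4,8,8a-hexahydroazulen-5(1H)-one (C6 epimer of 24) | O[C@@H]1C=C(C)C(=O)C[C@@]2(C)CC[C@@](O[Si](CC)(CC)CC)(C(C)C)[C@H]12
F2 | step 13 | (1R,3aR,8S,8aS)-3a,6-dimethyl-5-oxo-1-(propan-2-yl)-1-[(triethylsilyl)oxy]-1,2,3,3a,4,5,8,8a-octahydroazulen-8-yl 3,4-dimethoxybenzoate | COc1ccc(C(=O)O[C@H]2C=C(C)C(=O)C[C@@]3(C)CC[C@@](O[Si](CC)(CC)CC)(C(C)C)[C@H]23)cc1OC
F3 | step 10 | 1-{(1R,2S,3R)-1-methyl-2-[(naphthalen-2-ylmethoxy)methyl]-3-(propan-2-yl)-3-[(triethylsilyl)oxy]cyclopentyl}butan-2-ol (both C9 epimers) | CCC(O)C[C@@]1(C)CC[C@@](O[Si](CC)(CC)CC)(C(C)C)[C@@H]1COCc1ccc2ccccc2c1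
F4 | step 10 | 1-{(1R,2S,3R)-1-methyl-2-[(naphthalen-2-ylmethoxy)methyl]-3-(propan-2-yl)-3-[(triethylsilyl)oxy]cyclopentyl}butan-2-one | CCC(=O)C[C@@]1(C)CC[C@@](O[Si](CC)(CC)CC)(C(C)C)[C@@H]1COCc1ccc2ccccc2c1
F5 | step 10 | (Z)-hydroxymethylene ketone: 1-hydroxy-2-methyl-4-{(1R,2S,3R)-1-methyl-2-[(naphthalen-2-ylmethoxy)methyl]-3-(propan-2-yl)-3-[(triethylsilyl)oxy]cyclopentyl}but-1-en-3-one | O/C=C(/C)C(=O)C[C@@]1(C)CC[C@@](O[Si](CC)(CC)CC)(C(C)C)[C@@H]1COCc1ccc2ccccc2c1
F6 | step 10 | (1Z)-2-methyl-4-{(1R,2S,3R)-1-methyl-2-[(naphthalen-2-ylmethoxy)methyl]-3-(propan-2-yl)-3-[(triethylsilyl)oxy]cyclopentyl}-3-oxobut-1-en-1-yl trifluoromethanesulfonate | O=S(=O)(O/C=C(/C)C(=O)C[C@@]1(C)CC[C@@](O[Si](CC)(CC)CC)(C(C)C)[C@@H]1COCc1ccc2ccccc2c1)C(F)(F)F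
F7 | step 10 | (1Z)-4-{(1R,2S,3R)-2-(hydroxymethyl)-1-methyl-3-(propan-2-yl)-3-[(triethylsilyl)oxy]cyclopentyl}-2-methyl-3-oxobut-1-en-1-yl trifluoromethanesulfonate | O=S(=O)(O/C=C(/C)C(=O)C[C@@]1(C)CC[C@@](O[Si](CC)(CC)CC)(C(C)C)[C@@H]1CO)C(F)(F)F
F8 | step 10 | (1Z)-4-{(1R,2R,3R)-2-formyl-1-methyl-3-(propan-2-yl)-3-[(triethylsilyl)oxy]cyclopentyl}-2-methyl-3-oxobut-1-en-1-yl trifluoromethanesulfonate | O=S(=O)(O/C=C(/C)C(=O)C[C@@]1(C)CC[C@@](O[Si](CC)(CC)CC)(C(C)C)[C@@H]1C=O)C(F)(F)F
F9 | step 4 | (1R,2S,3S)-3-methyl-2-[(naphthalen-2-ylmethoxy)methyl]-1-(propan-2-yl)-3-[1-(trimethylsilyl)ethenyl]cyclopentan-1-ol | C=C([Si](C)(C)C)[C@@]1(C)CC[C@@](O)(C(C)C)[C@@H]1COCc1ccc2ccccc2c1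
F10 | step 4 | triethyl({(1R,2S,3S)-3-methyl-2-[(naphthalen-2-ylmethoxy)methyl]-1-(propan-2-yl)-3-[1-(trimethylsilyl)ethenyl]cyclopentyl}oxy)silane | C=C([Si](C)(C)C)[C@@]1(C)CC[C@@](O[Si](CC)(CC)CC)(C(C)C)[C@@H]1COCc1ccc2ccccc2c1
F11 | step 4 | 2-{(1S,2S,3R)-1-methyl-2-[(naphthalen-2-ylmethoxy)methyl]-3-(propan-2-yl)-3-[(triethylsilyl)oxy]cyclopentyl}-2-(trimethylsilyl)ethan-1-ol (both C10 epimers) | OCC([Si](C)(C)C)[C@@]1(C)CC[C@@](O[Si](CC)(CC)CC)(C(C)C)[C@@H]1COCc1ccc2ccccc2c1
F12 | step 4 | 2-{(1S,2S,3R)-1-methyl-2-[(naphthalen-2-ylmethoxy)methyl]-3-(propan-2-yl)-3-[(triethylsilyl)oxy]cyclopentyl}-2-(trimethylsilyl)acetaldehyde (both C10 epimers) | O=CC([Si](C)(C)C)[C@@]1(C)CC[C@@](O[Si](CC)(CC)CC)(C(C)C)[C@@H]1COCc1ccc2ccccc2c1
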